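**Plan**
- Numbering runs from the carboxyl carbon C1 to C17, the CH2 on the furan. The oxirane spans C6–C7, γ,δ to C3, so a carboxyl group at C3 can close a five-membered lactone onto C6 and onto no other alkene carbon; this singles out C6=C7 among three near-identical trisubstituted alkenes.
- Retrosynthesis: cut C2=C3 (Wittig); trade the oxirane for the C6–O/C7–I iodolactone of the C3 acid; cut the triene acid at C4–C5/C6–C7, C8–C9/C10–C11 and C12–C13/C14–C15 (Claisen bond/Grignard bond pairs); cut furan–C17 last.
- Forward: 3-bromofuran and oxetane give C15–C17; three rounds of isopropenyl Grignard addition, Johnson–Claisen rearrangement and reduction grow the all-E chain to the C3 acid. The γ-lactone is the only ring closed (step 12), it is transposed into the oxirane (step 13), and the C3 carbonyl then serves to attach C1–C2.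
- Stereochemistry: the chain alkenes are E from chair Claisen transition states and C2=C3 is E from a stabilized ylide. C6 and C7 come from catalyst-controlled anti iodolactonization of the E alkene; inversion at C7 on oxirane closure gives the trans (6S,7S) oxirane.

Key step: step 12

Assumption: the facial sense of the step 12 catalyst on this substrate rests on analogy only; the (1R,2R) form is written, and its (1S,2S) mirror image takes its place if a pilot run gives the mirror-image lactone.

Step 1
Reactants: 1 3-bromofuran; 2 oxetane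
Product: 4 3-(furan-3-yl)propan-1-ol, via furan-3-yllithium 3 (not isolated)
Conditions: n-BuLi, THF, −78 °C; then 2, BF3·OEt2, −78 °C; then H2O
Reagents that add atoms: none
Why: Bromine–lithium exchange at −78 °C gives the 3-lithiofuran before it can isomerize to the 2-lithio species, and BF3-activated SN2 ring opening of oxetane by this organolithium installs C15–C17 as the primary alcohol.

Step 2
Reactants: 4 3-(furan-3-yl)propan-1-ol
Product: 5 3-(furan-3-yl)propanal
Conditions: (COCl)2, DMSO, CH2Cl2, −78 °C; then Et3N, −78 to 0 °C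
Reagents that add atoms: none
Why: Swern oxidation should stop at the aldehyde under non-acidic conditions that leave the furan untouched.

Step 3
Reactants: 5 3-(furan-3-yl)propanal; 6 isopropenylmagnesium bromide
Product: 7 rac-5-(furan-3-yl)-2-methylpent-1-en-3-ol
Conditions: THF, −78 to 0 °C; then aq. NH4Cl
Reagents that add atoms: none
Why: Grignard 1,2-addition to the unhindered aldehyde forms C14–C15; the carbinol centre is racemic, which does not matter because step 4 destroys it.

Step 4
Reactants: 7 rac-5-(furan-3-yl)-2-methylpent-1-en-3-ol; 8 triethyl orthoacetate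
Product: 10 ethyl (4E)-7-(furan-3-yl)-4-methylhept-4-enoate, via ketene acetal 9 (not isolated)
Conditions: 8 (excess), EtCO2H (cat.), 140 °C, EtOH distilled off
Reagents that add atoms: none
Why: Johnson–Claisen rearrangement: acid-catalysed exchange with the orthoester and loss of ethanol give ketene acetal 9, whose chair [3,3]-sigmatropic shift with the furylethyl group equatorial forms C12–C13 and the E C14=C15 alkene.

Step 5
Reactants: 10 ethyl (4E)-7-(furan-3-yl)-4-methylhept-4-enoate
Product: 12 (4E)-7-(furan-3-yl)-4-methylhept-4-enal, via aluminium hemiacetal 11 (not isolated)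
Conditions: i-Bu2AlH (1.05 equiv), CH2Cl2, −78 °C; then aq. potassium sodium tartrate
Reagents that add atoms: none
Why: Partial ester reduction with i-Bu2AlH at −78 °C stops at the tetrahedral aluminium hemiacetal 11, which releases the C11 aldehyde only on aqueous work-up.

Step 6
Reactants: 12 (4E)-7-(furan-3-yl)-4-methylhept-4-enal; 6 isopropenylmagnesium bromide
Product: 13 rac-(6E)-9-(furan-3-yl)-2,6-dimethylnona-1,6-dien-3-ol
Conditions: THF, −78 to 0 °C; then aq. NH4Cl
Reagents that add atoms: none
Why: A second Grignard 1,2-addition forms C10–C11; the new carbinol centre is again racemic and transient.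

Step 7
Reactants: 13 rac-(6E)-9-(furan-3-yl)-2,6-dimethylnona-1,6-dien-3-ol; 8 triethyl orthoacetate
Product: 15 ethyl (4E,8E)-11-(furan-3-yl)-4,8-dimethylundeca-4,8-dienoate, via ketene acetal 14 (not isolated)
Conditions: 8 (excess), EtCO2H (cat.), 140 °C, EtOH distilled off
Reagents that add atoms: none
Why: Johnson–Claisen rearrangement through ketene acetal 14 and a chair transition state forms C8–C9 and the E C10=C11 alkene, with the existing alkene and the furan as spectators.

Step 8
Reactants: 15 ethyl (4E,8E)-11-(furan-3-yl)-4,8-dimethylundeca-4,8-dienoate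
Product: 17 (4E,8E)-11-(furan-3-yl)-4,8-dimethylundeca-4,8-dienal, via aluminium hemiacetal 16 (not isolated)
Conditions: i-Bu2AlH (1.05 equiv), CH2Cl2, −78 °C; then aq. potassium sodium tartrate
Reagents that add atoms: none
Why: Partial ester reduction with i-Bu2AlH, as in step 5, should give the C7 aldehyde through aluminium hemiacetal 16.

Step 9
Reactants: 17 (4E,8E)-11-(furan-3-yl)-4,8-dimethylundeca-4,8-dienal; 6 isopropenylmagnesium bromide
Product: 18 rac-(6E,10E)-13-(furan-3-yl)-2,6,10-trimethyltrideca-1,6,10-trien-3-ol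
Conditions: THF, −78 to 0 °C; then aq. NH4Cl
Reagents that add atoms: none
Why: A third Grignard 1,2-addition forms C6–C7; the racemic carbinol centre is removed in step 10.

Step 10
Reactants: 18 rac-(6E,10E)-13-(furan-3-yl)-2,6,10-trimethyltrideca-1,6,10-trien-3-ol; 8 triethyl orthoacetate
Product: 20 ethyl (4E,8E,12E)-15-(furan-3-yl)-4,8,12-trimethylpentadeca-4,8,12-trienoate, via ketene acetal 19 (not isolated)
Conditions: 8 (excess), EtCO2H (cat.), 140 °C, EtOH distilled off
Reagents that add atoms: none
Why: Johnson–Claisen rearrangement through ketene acetal 19 forms C4–C5 and the E C6=C7 alkene and places the C3 ester carbon γ,δ to that alkene.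

Step 11
Reactants: 20 ethyl (4E,8E,12E)-15-(furan-3-yl)-4,8,12-trimethylpentadeca-4,8,12-trienoate
Product: 21 (4E,8E,12E)-15-(furan-3-yl)-4,8,12-trimethylpentadeca-4,8,12-trienoic acid
Conditions: LiOH·H2O, THF/MeOH/H2O, 25 °C; then 1 M HCl to pH 4, 0 °C
Reagents that add atoms: lithium hydroxide, [Li+].[OH-]
Why: Saponification of the unhindered ethyl ester frees the C3 carboxylic acid needed as internal nucleophile; brief cold acidification should be tolerated by the furan and the alkenes.

Step 12
Reactants: 21 (4E,8E,12E)-15-(furan-3-yl)-4,8,12-trimethylpentadeca-4,8,12-trienoic acid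
Product: 22 (5S)-5-[(1R,4E,8E)-11-(furan-3-yl)-1-iodo-4,8-dimethylundeca-4,8-dienyl]-5-methyloxolan-2-one
Conditions: 1-[3,5-bis(trifluoromethyl)phenyl]-3-[(1R,2R)-2-(dipentylamino)cyclohexyl]urea (15 mol %), N-iodo-4-fluorophthalimide (1.05 equiv), I2 (cat.), toluene, −80 °C, dark; then aq. Na2S2O3
Reagents that add atoms: N-iodo-4-fluorophthalimide, O=C1N(I)C(=O)c2cc(F)ccc12
Why: Iodonium transfer from the N-iodoimide, relayed by the amine/I2 pair of the catalyst, is reversible at all three alkenes, but only the iodonium on C6=C7 has an internal nucleophile: the urea-bound C3 carboxylate opens it at the more substituted carbon C6, anti to iodine, forming the C6–O and C7–I bonds. The closest known reaction type is the catalytic enantioselective iodolactonization of γ,δ- and δ,ε-unsaturated acids by chiral tertiary amine–hydrogen-bond-donor catalysts. The γ-lactone closes in the 5-exo-trig mode, which is also the Markovnikov mode, since a 6-endo closure would need attack at the less substituted C7. The C6 configuration is set by the catalyst, which holds carboxylate and iodine donor together and so chooses the alkene face; C7 follows from C6 because anti addition across the E alkene is stereospecific, giving the (5S,1′R) lactone. Site selectivity is secured by the tether length, because capture of an iodonium on C10=C11 or C14=C15 would need a ring of nine or more members. The furan should be spared because intramolecular capture at −80 °C is faster than ring iodination, and iodonium formed elsewhere simply reverts.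

Step 13
Reactants: 22 (5S)-5-[(1R,4E,8E)-11-(furan-3-yl)-1-iodo-4,8-dimethylundeca-4,8-dienyl]-5-methyloxolan-2-one
Product: 24 methyl 3-[(2S,3S)-3-[(3E,7E)-10-(furan-3-yl)-3,7-dimethyldeca-3,7-dienyl]-2-methyloxiran-2-yl]propanoate, via iodohydrin methyl ester 23 (not isolated)
Conditions: K2CO3, MeOH, 0 to 25 °C
Reagents that add atoms: methanol, CO
Why: Methanolysis of the lactone (transesterification) releases the tertiary C6 alkoxide of 23, which displaces iodide at C7 in a 3-exo-tet Williamson closure with inversion, so C6 keeps its configuration and the anti iodohydrin becomes the trans (2S,3S) oxirane.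

Step 14
Reactants: 24 methyl 3-[(2S,3S)-3-[(3E,7E)-10-(furan-3-yl)-3,7-dimethyldeca-3,7-dienyl]-2-methyloxiran-2-yl]propanoate
Product: 26 3-[(2S,3S)-3-[(3E,7E)-10-(furan-3-yl)-3,7-dimethyldeca-3,7-dienyl]-2-methyloxiran-2-yl]propanal, via aluminium hemiacetal 25 (not isolated)
Conditions: i-Bu2AlH (1.1 equiv), CH2Cl2, −78 °C; then aq. potassium sodium tartrate
Reagents that add atoms: none
Why: Partial ester reduction with i-Bu2AlH at −78 °C through aluminium hemiacetal 25 should give the C3 aldehyde, the trisubstituted oxirane being inert to the hydride at this temperature and neither stereocentre being touched.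

Step 15
Reactants: 26 3-[(2S,3S)-3-[(3E,7E)-10-(furan-3-yl)-3,7-dimethyldeca-3,7-dienyl]-2-methyloxiran-2-yl]propanal; 27 ethyl 2-(triphenyl-λ5-phosphanylidene)propanoate
Product: 28 ethyl (2E)-5-[(2S,3S)-3-[(3E,7E)-10-(furan-3-yl)-3,7-dimethyldeca-3,7-dienyl]-2-methyloxiran-2-yl]-2-methylpent-2-enoate
Conditions: CH2Cl2, 25 °C
Reagents that add atoms: none
Why: Wittig olefination with the stabilized α-methyl ylide forms C2=C3 with E geometry (ester trans to the chain) under neutral conditions that leave oxirane and furan intact.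

Step 16
Reactants: 28 ethyl (2E)-5-[(2S,3S)-3-[(3E,7E)-10-(furan-3-yl)-3,7-dimethyldeca-3,7-dienyl]-2-methyloxiran-2-yl]-2-methylpent-2-enoate
Product: 29 (2E)-5-[(2S,3S)-3-[(3E,7E)-10-(furan-3-yl)-3,7-dimethyldeca-3,7-dienyl]-2-methyloxiran-2-yl]-2-methylpent-2-enoic acid
Conditions: LiOH·H2O, THF/MeOH/H2O, 25 °C; then aq. NaH2PO4 to pH 5, 0 °C
Reagents that add atoms: lithium hydroxide, [Li+].[OH-]
Why: Saponification gives the carboxylate while the hindered trisubstituted oxirane resists hydroxide at room temperature, and buffered protonation at pH 5 should liberate the acid without acid-catalysed oxirane opening.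

**Compound list**
1 | 3-bromofuran | Brc1ccoc1 | starting material
2 | oxetane | C1COC1 | starting material
3 | furan-3-yllithium | [Li]c1ccoc1 | intermediate (not isolated)
4 | 3-(furan-3-yl)propan-1-ol | OCCCc1ccoc1 | intermediate
5 | 3-(furan-3-yl)propanal | O=CCCc1ccoc1 | intermediate
6 | isopropenylmagnesium bromide | CC(=C)[Mg]Br | starting material
7 | rac-5-(furan-3-yl)-2-methylpent-1-en-3-ol | C=C(C)C(O)CCc1ccoc1 | intermediate
8 | triethyl orthoacetate | CCOC(C)(OCC)OCC | starting material
9 | 3-[3-(1-ethoxyethenoxy)-4-methylpent-4-enyl]furan (ketene acetal) | C=C(OCC)OC(CCc1ccoc1)C(C)=C | intermediate (not isolated)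
10 | ethyl (4E)-7-(furan-3-yl)-4-methylhept-4-enoate | CCOC(=O)CC/C(C)=C/CCc1ccoc1 | intermediate
11 | [(4E)-1-ethoxy-7-(furan-3-yl)-4-methylhept-4-enoxy]bis(2-methylpropyl)alumane (aluminium hemiacetal, both configurations at the acetal carbon) | CCOC(CC/C(C)=C/CCc1ccoc1)O[Al](CC(C)C)CC(C)C | intermediate (not isolated)
12 | (4E)-7-(furan-3-yl)-4-methylhept-4-enal | O=CCC/C(C)=C/CCc1ccoc1 | intermediate
13 | rac-(6E)-9-(furan-3-yl)-2,6-dimethylnona-1,6-dien-3-ol | C=C(C)C(O)CC/C(C)=C/CCc1ccoc1 | intermediate
14 | 3-[(3E)-7-(1-ethoxyethenoxy)-4,8-dimethylnona-3,8-dienyl]furan (ketene acetal) | C=C(OCC)OC(CC/C(C)=C/CCc1ccoc1)C(C)=C | intermediate (not isolated)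
15 | ethyl (4E,8E)-11-(furan-3-yl)-4,8-dimethylundeca-4,8-dienoate | CCOC(=O)CC/C(C)=C/CC/C(C)=C/CCc1ccoc1 | intermediate
16 | [(4E,8E)-1-ethoxy-11-(furan-3-yl)-4,8-dimethylundeca-4,8-dienoxy]bis(2-methylpropyl)alumane (aluminium hemiacetal, both configurations at the acetal carbon) | CCOC(CC/C(C)=C/CC/C(C)=C/CCc1ccoc1)O[Al](CC(C)C)CC(C)C | intermediate (not isolated)
17 | (4E,8E)-11-(furan-3-yl)-4,8-dimethylundeca-4,8-dienal | O=CCC/C(C)=C/CC/C(C)=C/CCc1ccoc1 | intermediate
18 | rac-(6E,10E)-13-(furan-3-yl)-2,6,10-trimethyltrideca-1,6,10-trien-3-ol | C=C(C)C(O)CC/C(C)=C/CC/C(C)=C/CCc1ccoc1 | intermediate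
19 | 3-[(3E,7E)-11-(1-ethoxyethenoxy)-4,8,12-trimethyltrideca-3,7,12-trienyl]furan (ketene acetal) | C=C(OCC)OC(CC/C(C)=C/CC/C(C)=C/CCc1ccoc1)C(C)=C | intermediate (not isolated)
20 | ethyl (4E,8E,12E)-15-(furan-3-yl)-4,8,12-trimethylpentadeca-4,8,12-trienoate | CCOC(=O)CC/C(C)=C/CC/C(C)=C/CC/C(C)=C/CCc1ccoc1 | intermediate
21 | (4E,8E,12E)-15-(furan-3-yl)-4,8,12-trimethylpentadeca-4,8,12-trienoic acid | C/C(=C\CCc1ccoc1)CC/C=C(\C)CC/C=C(\C)CCC(=O)O | intermediate
22 | (5S)-5-[(1R,4E,8E)-11-(furan-3-yl)-1-iodo-4,8-dimethylundeca-4,8-dienyl]-5-methyloxolan-2-one | C/C(=C\CCc1ccoc1)CC/C=C(\C)CC[C@@H](I)[C@]1(C)CCC(=O)O1 | intermediate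
23 | methyl (4S,5R,8E,12E)-15-(furan-3-yl)-4-hydroxy-5-iodo-4,8,12-trimethylpentadeca-8,12-dienoate (present as its potassium alkoxide) | C/C(=C\CCc1ccoc1)CC/C=C(\C)CC[C@@H](I)[C@](O)(C)CCC(=O)OC | intermediate (not isolated)
24 | methyl 3-[(2S,3S)-3-[(3E,7E)-10-(furan-3-yl)-3,7-dimethyldeca-3,7-dienyl]-2-methyloxiran-2-yl]propanoate | C/C(=C\CCc1ccoc1)CC/C=C(\C)CC[C@@H]1O[C@@]1(C)CCC(=O)OC | intermediate
25 | [3-[(2S,3S)-3-[(3E,7E)-10-(furan-3-yl)-3,7-dimethyldeca-3,7-dienyl]-2-methyloxiran-2-yl]-1-methoxypropoxy]bis(2-methylpropyl)alumane (aluminium hemiacetal, both configurations at the acetal carbon) | C/C(=C\CCc1ccoc1)CC/C=C(\C)CC[C@@H]1O[C@@]1(C)CCC(OC)O[Al](CC(C)C)CC(C)C | intermediate (not isolated)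
26 | 3-[(2S,3S)-3-[(3E,7E)-10-(furan-3-yl)-3,7-dimethyldeca-3,7-dienyl]-2-methyloxiran-2-yl]propanal | C/C(=C\CCc1ccoc1)CC/C=C(\C)CC[C@@H]1O[C@@]1(C)CCC=O | intermediate
27 | ethyl 2-(triphenyl-λ5-phosphanylidene)propanoate | CCOC(=O)C(C)=P(c1ccccc1)(c1ccccc1)c1ccccc1 | starting material
28 | ethyl (2E)-5-[(2S,3S)-3-[(3E,7E)-10-(furan-3-yl)-3,7-dimethyldeca-3,7-dienyl]-2-methyloxiran-2-yl]-2-methylpent-2-enoate | C/C(=C\CCc1ccoc1)CC/C=C(\C)CC[C@@H]1O[C@@]1(C)CC/C=C(\C)C(=O)OCC | intermediate
29 | (2E)-5-[(2S,3S)-3-[(3E,7E)-10-(furan-3-yl)-3,7-dimethyldeca-3,7-dienyl]-2-methyloxiran-2-yl]-2-methylpent-2-enoic acid | C/C(=C\CCc1ccoc1)CC/C=C(\C)CC[C@@H]1O[C@@]1(C)CC/C=C(\C)C(=O)O | target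

**Step count**
Total: 16 steps. Longest linear sequence: 16 steps, from 3-bromofuran 1 to 29.

**Steps most likely to fail, riskiest first**

Step 12. The catalyst may discriminate poorly between the two faces of an alkene that carries only alkyl groups; a lesser risk is iodination of the furan or cation–olefin cyclization if the intramolecular trap is slowed. The fallback sets out from acid 21 and comes back at 22. Uncatalysed iodolactonization (I2, NaHCO3, MeCN/H2O, 0 °C, dark) keeps the tether-based site selectivity and the anti addition. It should give 22 as a racemate with its mirror image (5R)-5-[(1S,4E,8E)-11-(furan-3-yl)-1-iodo-4,8-dimethylundeca-4,8-dienyl]-5-methyloxolan-2-one F1. Preparative chromatography on an amylose tris(3,5-dimethylphenylcarbamate) stationary phase then separates 22 from F1. The absolute configuration then rests on resolution, not on catalysis.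

Step 14. The hemiacetal may collapse before the quench, leading to over-reduction to the primary alcohol, and the aluminium reagent may open the oxirane. The fallback sets out from ester 24 and comes back at 26 by changing the acyl derivative. MeNH(OMe)·HCl with i-PrMgCl in THF at −20 °C should convert 24 into the Weinreb amide 3-[(2S,3S)-3-[(3E,7E)-10-(furan-3-yl)-3,7-dimethyldeca-3,7-dienyl]-2-methyloxiran-2-yl]-N-methoxy-N-methylpropanamide F2. LiAlH4 in THF at −78 °C then gives 26, because the chelated tetrahedral intermediate cannot accept a second hydride.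

Step 16. Hydrolysis of the hindered α-methyl enoate may be slow, and the oxirane may open (or the furan degrade) while the free acid is liberated. The fallback sets out from aldehyde 26 and comes back at 29 with an ester that is removed under neutral conditions.
- Allyl 2-bromopropanoate and PPh3 give [1-oxo-1-(prop-2-enoxy)propan-2-yl]triphenylphosphonium bromide F3.
- Aqueous NaOH converts F3 into the ylide prop-2-enyl 2-(triphenyl-λ5-phosphanylidene)propanoate F4.
- Wittig olefination of 26 with F4 in CH2Cl2 should give prop-2-enyl (2E)-5-[(2S,3S)-3-[(3E,7E)-10-(furan-3-yl)-3,7-dimethyldeca-3,7-dienyl]-2-methyloxiran-2-yl]-2-methylpent-2-enoate F5.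
- Allyl transfer to morpholine with Pd(PPh3)4 (zerovalent palladium, 5 mol %) in THF at 25 °C, followed by a pH 5 NaH2PO4 wash, releases 29 without hydroxide or strong acid.

**Further compounds**
F1 | step 12 | (5R)-5-[(1S,4E,8E)-11-(furan-3-yl)-1-iodo-4,8-dimethylundeca-4,8-dienyl]-5-methyloxolan-2-one | C/C(=C\CCc1ccoc1)CC/C=C(\C)CC[C@H](I)[C@@]1(C)CCC(=O)O1
F2 | step 14 | 3-[(2S,3S)-3-[(3E,7E)-10-(furan-3-yl)-3,7-dimethyldeca-3,7-dienyl]-2-methyloxiran-2-yl]-N-methoxy-N-methylpropanamide | C/C(=C\CCc1ccoc1)CC/C=C(\C)CC[C@@H]1O[C@@]1(C)CCC(=O)N(C)OC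
F3 | step 16 | [1-oxo-1-(prop-2-enoxy)propan-2-yl]triphenylphosphonium bromide | C=CCOC(=O)C(C)[P+](c1ccccc1)(c1ccccc1)c1ccccc1.[Br-]
F4 | step 16 | prop-2-enyl 2-(triphenyl-λ5-phosphanylidene)propanoate | C=CCOC(=O)C(C)=P(c1ccccc1)(c1ccccc1)c1ccccc1
F5 | step 16 | prop-2-enyl (2E)-5-[(2S,3S)-3-[(3E,7E)-10-(furan-3-yl)-3,7-dimethyldeca-3,7-dienyl]-2-methyloxiran-2-yl]-2-methylpent-2-enoate | C/C(=C\CCc1ccoc1)CC/C=C(\C)CC[C@@H]1O[C@@]1(C)CC/C=C(\C)C(=O)OCC=C
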